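**Plan**

- Retrosynthetic cuts, in order: C1–C8a (Bischler–Napieralski closure of an acetamide), C1'–C2' of the naphthalene, C1'–C8a' and C3'–C4' (two carbonyl additions), C5–C1' (formylation of ring A) and C4–C4a (aryl Grignard opening of an alanine-derived sulfamidate).
- Enabling feature: in the substituted naphthalene ring, C1' carries ring A, C2' a one-carbon group and C4' an oxygen. This is the pattern left when the α-carbon of an aldehyde adds to a diaryl ketone (C1') that sits ortho to a 4-oxobutanoyl chain (C4', C3', C2' and the formyl carbon).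
- Forward order: the aminopropyl chain goes onto ring A, C1' is attached to C5 as a formyl group, the methoxyphenyl building block is joined and the diol oxidised to the diketone. The second naphthalene ring is then closed (ring and axis together), C2'-CHO is taken down to CH3, and the nitrogen ring is closed last.
- Stereochemistry: C3 (S) is carried unchanged from L-alanine through sulfamidate 2. The C5–C1' axis is set by the chiral pyrrolidine catalyst in the ring-forming aldol step and is locked by its four ortho substituents.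

Key step: step 8

Assumption: the structure given defines only C3 (S). The P axis is taken as the goal; step 8 is written with the (S)-catalyst, and the mirror-image catalyst is used instead if a trial shows that it is the one that delivers this axis.

Remark: the SMILES strings cannot show the axis, so the names carry it. Compounds 20–22 are M and 23–25 are P for one and the same spatial arrangement, because C2' ranks above C8a' while it bears CHO or CH2OH and below it once it bears CH3.

**Route**

Step 1
Reactants: 1 1-bromo-3,5-dimethoxybenzene; 2 tert-butyl (4S)-4-methyl-1,2,3-oxathiazolidine-3-carboxylate 2,2-dioxide (commercial, made from Boc-L-alaninol)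
Product: 6 (2S)-1-(3,5-dimethoxyphenyl)propan-2-amine, via aryl Grignard reagent 3 (not isolated), via N-sulfonated Boc amine salt 4 (not isolated), via Boc carbamate 5 (not isolated)
Conditions: Mg, THF, 40 °C; then 2, CuI (10 mol%), THF, −20 °C to rt; then 3 M HCl, MeOH, 50 °C; aq. NaOH work-up
Reagents that add atoms: none
Why: Copper-catalysed SN2 opening of the cyclic sulfamidate by the aryl Grignard reagent takes place at the unsubstituted CH2–O carbon, so the alanine-derived centre stays S, and the acid then hydrolyses the N-sulfonate and removes the Boc group.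

Step 2
Reactants: 6 (2S)-1-(3,5-dimethoxyphenyl)propan-2-amine
Product: 7 (2S)-N,N-dibenzyl-1-(3,5-dimethoxyphenyl)propan-2-amine
Conditions: BnBr (2.3 equiv), K2CO3, MeCN, 70 °C
Reagents that add atoms: benzyl bromide, BrCc1ccccc1
Why: Twofold SN2 N-benzylation stops at the hindered tertiary amine, which has no N–H, tolerates organolithium reagents and oxidants, and is later removed by hydrogenolysis.

Step 3
Reactants: 7 (2S)-N,N-dibenzyl-1-(3,5-dimethoxyphenyl)propan-2-amine
Product: 9 2-[(2S)-2-(dibenzylamino)propyl]-4,6-dimethoxybenzaldehyde, via aryl iminium chloride 8 (not isolated)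
Conditions: POCl3, DMF, 0 to 60 °C; then H2O, aq. NaOH to pH 9
Reagents that add atoms: N,N-dimethylformamide, CN(C)C=O; water, O
Why: Vilsmeier–Haack formylation of a 3,5-dimethoxyalkylbenzene should go to the position para to one methoxy group and ortho to the chain (the site between the two methoxy groups being the minor one), which places the future C1' carbon on C5.

Step 4
Reactants: 10 2-(2-bromoethyl)-1,3-dioxolane; 11 2-bromo-6-methoxybenzaldehyde
Product: 13 1-(2-bromo-6-methoxyphenyl)-3-(1,3-dioxolan-2-yl)propan-1-ol (racemic), via dioxolanylethyl Grignard reagent 12 (not isolated)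
Conditions: Mg, THF, 25–30 °C; then 11, THF, 0 °C; aq. NH4Cl
Reagents that add atoms: none
Why: Grignard 1,2-addition to the aldehyde is far faster than any reaction at the aryl bromide or the dioxolane and installs the four-carbon chain with its terminal aldehyde masked.

Step 5
Reactants: 13 1-(2-bromo-6-methoxyphenyl)-3-(1,3-dioxolan-2-yl)propan-1-ol (1.3 equiv); 9 2-[(2S)-2-(dibenzylamino)propyl]-4,6-dimethoxybenzaldehyde
Product: 15 1-[2-({2-[(2S)-2-(dibenzylamino)propyl]-4,6-dimethoxyphenyl}(hydroxy)methyl)-6-methoxyphenyl]-3-(1,3-dioxolan-2-yl)propan-1-ol (mixture of carbinol epimers; used crude), via dilithio species 14 (not isolated)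
Conditions: n-BuLi (2.2 equiv), THF, −78 °C; then 9, −78 to −20 °C; aq. NH4Cl
Reagents that add atoms: none
Why: Deprotonation of the alcohol and bromine–lithium exchange give an alkoxide-bearing aryllithium that adds to the hindered but non-enolisable aldehyde (aryllithium 1,2-addition), and the two carbinol centres, formed unselectively, are erased in the next step.

Step 6
Reactants: 15 the diol from step 5
Product: 16 1-[2-{2-[(2S)-2-(dibenzylamino)propyl]-4,6-dimethoxybenzoyl}-6-methoxyphenyl]-3-(1,3-dioxolan-2-yl)propan-1-one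
Conditions: Dess–Martin periodinane (3 equiv), NaHCO3, CH2Cl2, 0 °C to rt
Reagents that add atoms: none
Why: Buffered Dess–Martin oxidation converts both benzylic carbinols into ketones without acid, sparing the tertiary amine, the dioxolane and the easily ionised electron-rich benzhydrol, and any cyclic hemiketal formed after the first oxidation reopens and is oxidised in turn.

Step 7
Reactants: 16 the diketone acetal from step 6
Product: 17 4-[2-{2-[(2S)-2-(dibenzylamino)propyl]-4,6-dimethoxybenzoyl}-6-methoxyphenyl]-4-oxobutanal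
Conditions: 1 M HCl, THF, rt; aq. NaHCO3 work-up; used without delay
Reagents that add atoms: water, O
Why: Acid-catalysed acetal hydrolysis frees the aldehyde while the protonated amine and the two aryl ketones are inert, and the mild aqueous conditions stay short of furan formation from the 1,4-dicarbonyl unit.

Step 8
Reactants: 17 4-[2-{2-[(2S)-2-(dibenzylamino)propyl]-4,6-dimethoxybenzoyl}-6-methoxyphenyl]-4-oxobutanal
Product: 20 (M)-1-{2-[(2S)-2-(dibenzylamino)propyl]-4,6-dimethoxyphenyl}-4-hydroxy-5-methoxynaphthalene-2-carbaldehyde, via aldol adduct 18 (not isolated), via dihydronaphthalenone 19 (not isolated)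
Conditions: (S)-5-(pyrrolidin-2-yl)-1H-tetrazole (20 mol%), CF3CO2H (1.0 equiv), CHCl3 (dilute), 25 to 45 °C; aq. NaHCO3 work-up
Reagents that add atoms: none
Why: The pyrrolidine nitrogen condenses with the aldehyde, and the enamine carbon (future C2') adds to the diaryl ketone carbon (future C1') while the tetrazole N–H hydrogen-bonds the ketone oxygen, giving adduct 18; loss of water gives enal 19, and tautomerisation of the C4' ketone to the naphthol aromatises the new ring and releases the catalyst. The closest known reaction type is the secondary-amine-catalysed atroposelective arene-forming aldol condensation of aryl ketoaldehydes, applied here to a biaryl with four ortho substituents. The single ring formed closes in the 6-(enolexo)-exo-trig mode. The new stereo element is the C5–C1' axis: the catalyst fixes which face of the ketone is attacked, ring A in 18 is held as one rotamer because the enamine must pass the methoxy flank and not the larger aminopropyl flank, and dehydration transfers this central chirality to the axis, so the catalyst and not the remote C3 centre should decide its sense. The step needs C2' and not C3' to be the nucleophile (six-membered ring, no indanone); this is secured because only the aldehyde forms an enamine, the ketone between two ortho substituents being inert to the amine, while one equivalent of CF3CO2H keeps the dibenzylamino group protonated so that it cannot take the acidic proton from the catalyst. The gain of a naphthalene ring makes the closure irreversible and pays for attack on a hindered ketone.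

Step 9
Reactants: 20 the naphthol aldehyde from step 8
Product: 21 (M)-1-{2-[(2S)-2-(dibenzylamino)propyl]-4,6-dimethoxyphenyl}-4,5-dimethoxynaphthalene-2-carbaldehyde
Conditions: CH3I (1.3 equiv), Cs2CO3, DMF, 0 °C to rt
Reagents that add atoms: iodomethane, CI
Why: Williamson O-methylation of the naphtholate should be much faster than quaternisation of the crowded N,N-dibenzyl sec-alkyl amine when only a small excess of iodomethane is used.

Step 10
Reactants: 21 the dimethoxy aldehyde from step 9
Product: 22 (M)-[1-{2-[(2S)-2-(dibenzylamino)propyl]-4,6-dimethoxyphenyl}-4,5-dimethoxynaphthalen-2-yl]methanol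
Conditions: NaBH4, MeOH/THF, 0 °C
Reagents that add atoms: none
Why: Borohydride reduction of the only carbonyl group left gives the naphthylmethanol, so the primary amine set free later never meets an aldehyde.

Step 11
Reactants: 22 the naphthylmethanol from step 10
Product: 23 (P)-(2S)-1-[2-(4,5-dimethoxy-2-methylnaphthalen-1-yl)-3,5-dimethoxyphenyl]propan-2-amine
Conditions: H2 (4 bar), Pd(OH)2/C, EtOH/AcOH, HCl (1.1 equiv), 40 °C; aq. NaOH work-up
Reagents that add atoms: none
Why: Acid-assisted hydrogenolysis cleaves the benzylic C–O bond of the naphthylmethanol and both N-benzyl groups in one operation, leaving the homobenzylic C3–N bond and the axis untouched (the change from M to P is one of CIP rank only).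

Step 12
Reactants: 23 the primary amine from step 11
Product: 24 (P)-N-{(2S)-1-[2-(4,5-dimethoxy-2-methylnaphthalen-1-yl)-3,5-dimethoxyphenyl]propan-2-yl}acetamide
Conditions: Ac2O, Et3N, CH2Cl2, 0 °C to rt
Reagents that add atoms: acetic anhydride, CC(=O)OC(C)=O
Why: N-acylation of the primary amine supplies C1 and its methyl group as the amide needed for ring closure.

Step 13
Reactants: 24 the acetamide from step 12
Product: 25 O-methylancistrocladinine, (3S,P)-5-(4,5-dimethoxy-2-methylnaphthalen-1-yl)-6,8-dimethoxy-1,3-dimethyl-3,4-dihydroisoquinoline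
Conditions: POCl3, MeCN, 80 °C; aq. NaOH work-up
Reagents that add atoms: none
Why: Bischler–Napieralski cyclodehydration: the nitrilium ion attacks C8a, the only free position ortho to the chain and activated by the ortho and para methoxy groups, while C3 is not a reacting centre and the axis with four ortho substituents should not rotate at this temperature.

**Compound list**

1 | 1-bromo-3,5-dimethoxybenzene | COc1cc(Br)cc(OC)c1 | starting material
2 | tert-butyl (4S)-4-methyl-1,2,3-oxathiazolidine-3-carboxylate 2,2-dioxide | C[C@H]1COS(=O)(=O)N1C(=O)OC(C)(C)C | starting material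
3 | (3,5-dimethoxyphenyl)magnesium bromide | COc1cc(OC)cc([Mg]Br)c1 | intermediate (not isolated)
4 | bromomagnesium N-(tert-butoxycarbonyl)-N-[(2S)-1-(3,5-dimethoxyphenyl)propan-2-yl]sulfamate | COc1cc(OC)cc(C[C@H](C)N(C(=O)OC(C)(C)C)S(=O)(=O)[O-])c1.[Mg+2].[Br-] | intermediate (not isolated)
5 | tert-butyl N-[(2S)-1-(3,5-dimethoxyphenyl)propan-2-yl]carbamate | COc1cc(OC)cc(C[C@H](C)NC(=O)OC(C)(C)C)c1 | intermediate (not isolated)
6 | (2S)-1-(3,5-dimethoxyphenyl)propan-2-amine | COc1cc(OC)cc(C[C@H](C)N)c1 | intermediate
7 | (2S)-N,N-dibenzyl-1-(3,5-dimethoxyphenyl)propan-2-amine | COc1cc(OC)cc(C[C@H](C)N(Cc2ccccc2)Cc2ccccc2)c1 | intermediate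
8 | N-({2-[(2S)-2-(dibenzylamino)propyl]-4,6-dimethoxyphenyl}methylidene)-N-methylmethanaminium chloride | C[N+](C)=Cc1c(OC)cc(OC)cc1C[C@H](C)N(Cc1ccccc1)Cc1ccccc1.[Cl-] | intermediate (not isolated)
9 | 2-[(2S)-2-(dibenzylamino)propyl]-4,6-dimethoxybenzaldehyde | O=Cc1c(OC)cc(OC)cc1C[C@H](C)N(Cc1ccccc1)Cc1ccccc1 | intermediate
10 | 2-(2-bromoethyl)-1,3-dioxolane | BrCCC1OCCO1 | starting material
11 | 2-bromo-6-methoxybenzaldehyde | COc1cccc(Br)c1C=O | starting material
12 | [2-(1,3-dioxolan-2-yl)ethyl]magnesium bromide | Br[Mg]CCC1OCCO1 | intermediate (not isolated)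
13 | 1-(2-bromo-6-methoxyphenyl)-3-(1,3-dioxolan-2-yl)propan-1-ol (racemic) | COc1cccc(Br)c1C(O)CCC1OCCO1 | intermediate
14 | lithium 3-(1,3-dioxolan-2-yl)-1-(2-lithio-6-methoxyphenyl)propan-1-olate | [Li]OC(CCC1OCCO1)c1c([Li])cccc1OC | intermediate (not isolated)
15 | 1-[2-({2-[(2S)-2-(dibenzylamino)propyl]-4,6-dimethoxyphenyl}(hydroxy)methyl)-6-methoxyphenyl]-3-(1,3-dioxolan-2-yl)propan-1-ol (carbinol epimers) | COc1cccc(C(O)c2c(OC)cc(OC)cc2C[C@H](C)N(Cc2ccccc2)Cc2ccccc2)c1C(O)CCC1OCCO1 | intermediate
16 | 1-[2-{2-[(2S)-2-(dibenzylamino)propyl]-4,6-dimethoxybenzoyl}-6-methoxyphenyl]-3-(1,3-dioxolan-2-yl)propan-1-one | COc1cccc(C(=O)c2c(OC)cc(OC)cc2C[C@H](C)N(Cc2ccccc2)Cc2ccccc2)c1C(=O)CCC1OCCO1 | intermediate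
17 | 4-[2-{2-[(2S)-2-(dibenzylamino)propyl]-4,6-dimethoxybenzoyl}-6-methoxyphenyl]-4-oxobutanal | O=CCCC(=O)c1c(OC)cccc1C(=O)c1c(OC)cc(OC)cc1C[C@H](C)N(Cc1ccccc1)Cc1ccccc1 | intermediate (key-step precursor)
18 | 1-{2-[(2S)-2-(dibenzylamino)propyl]-4,6-dimethoxyphenyl}-1-hydroxy-5-methoxy-4-oxo-1,2,3,4-tetrahydronaphthalene-2-carbaldehyde (C1' and C2' set by the catalyst, transient) | O=CC1CC(=O)c2c(OC)cccc2C1(O)c1c(OC)cc(OC)cc1C[C@H](C)N(Cc1ccccc1)Cc1ccccc1 | intermediate (not isolated)
19 | 1-{2-[(2S)-2-(dibenzylamino)propyl]-4,6-dimethoxyphenyl}-5-methoxy-4-oxo-3,4-dihydronaphthalene-2-carbaldehyde | O=CC1=C(c2c(OC)cc(OC)cc2C[C@H](C)N(Cc2ccccc2)Cc2ccccc2)c2cccc(OC)c2C(=O)C1 | intermediate (not isolated)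
20 | (M)-1-{2-[(2S)-2-(dibenzylamino)propyl]-4,6-dimethoxyphenyl}-4-hydroxy-5-methoxynaphthalene-2-carbaldehyde | O=Cc1cc(O)c2c(OC)cccc2c1-c1c(OC)cc(OC)cc1C[C@H](C)N(Cc1ccccc1)Cc1ccccc1 | intermediate (key-step product)
21 | (M)-1-{2-[(2S)-2-(dibenzylamino)propyl]-4,6-dimethoxyphenyl}-4,5-dimethoxynaphthalene-2-carbaldehyde | O=Cc1cc(OC)c2c(OC)cccc2c1-c1c(OC)cc(OC)cc1C[C@H](C)N(Cc1ccccc1)Cc1ccccc1 | intermediate
22 | (M)-[1-{2-[(2S)-2-(dibenzylamino)propyl]-4,6-dimethoxyphenyl}-4,5-dimethoxynaphthalen-2-yl]methanol | OCc1cc(OC)c2c(OC)cccc2c1-c1c(OC)cc(OC)cc1C[C@H](C)N(Cc1ccccc1)Cc1ccccc1 | intermediate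
23 | (P)-(2S)-1-[2-(4,5-dimethoxy-2-methylnaphthalen-1-yl)-3,5-dimethoxyphenyl]propan-2-amine | Cc1cc(OC)c2c(OC)cccc2c1-c1c(OC)cc(OC)cc1C[C@H](C)N | intermediate
24 | (P)-N-{(2S)-1-[2-(4,5-dimethoxy-2-methylnaphthalen-1-yl)-3,5-dimethoxyphenyl]propan-2-yl}acetamide | Cc1cc(OC)c2c(OC)cccc2c1-c1c(OC)cc(OC)cc1C[C@H](C)NC(C)=O | intermediate
25 | O-methylancistrocladinine, (3S,P) | COc1cc(OC)c(-c2c(C)cc(OC)c3c(OC)cccc23)c2c1C(C)=N[C@@H](C)C2 | target

**Count and risks**

Total steps: 13. Longest linear sequence: 12 steps (steps 1–3 and 5–13, from 1); step 4 is a one-step side branch.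

Steps most likely to fail:

1. Step 8. The enamine may add only slowly or reversibly to a ketone carbon flanked on ring A by a methoxy group and the aminopropyl chain, and the catalyst may not impose a single sense on the axis, since facial choice at the ketone and the rotamer of ring A must both be controlled. Fallback: stereocontrol is moved from the catalyst to a separation that uses C3 as an internal resolving handle. Setting out from 17, the ring is closed with an achiral amine salt (pyrrolidinium acetate, toluene, 70 °C), which should give 20 together with its axis epimer, (P)-1-{2-[(2S)-2-(dibenzylamino)propyl]-4,6-dimethoxyphenyl}-4-hydroxy-5-methoxynaphthalene-2-carbaldehyde F1. Because of C3 the two atropisomers are diastereomers; they are separated by chromatography or by crystallisation of a salt of the tertiary amine, and 20 returns to the route at step 9.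

2. Step 11. Hydrogenolysis of the C–O bond may stall because the naphthalene cannot lie flat on the metal next to the perpendicular ring A, and forcing conditions may begin to saturate the naphthalene. Fallback: the C–O bond is removed by hydride displacement and the hydrogenolysis is left with the unhindered N-benzyl groups only. Setting out from 22, CH3SO2Cl/Et3N in CH2Cl2 gives the naphthylmethyl mesylate, (M)-[1-{2-[(2S)-2-(dibenzylamino)propyl]-4,6-dimethoxyphenyl}-4,5-dimethoxynaphthalen-2-yl]methyl methanesulfonate F2. LiBHEt3 in THF reduces it to (P)-(2S)-N,N-dibenzyl-1-[2-(4,5-dimethoxy-2-methylnaphthalen-1-yl)-3,5-dimethoxyphenyl]propan-2-amine F3, and H2 with Pd(OH)2/C in EtOH at rt then removes the benzyl groups to give 23.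

3. Step 6. The electron-rich diaryl carbinol of 15 may ionise under traces of acid and close onto the neighbouring hydroxyl to a cyclic ether before it is oxidised, or the oxidation may stop at a cyclic hemiketal. Fallback: the diketone is reached through a phthalide, so that a free diaryl carbinol never sits next to a second carbinol. Setting out from 9, commercial N,N-diethyl-2-methoxybenzamide is lithiated ortho to the amide (s-BuLi, TMEDA, THF, −78 °C) to N,N-diethyl-2-lithio-6-methoxybenzamide F4. This adds to 9 to give the hydroxy amide N,N-diethyl-2-({2-[(2S)-2-(dibenzylamino)propyl]-4,6-dimethoxyphenyl}(hydroxy)methyl)-6-methoxybenzamide F5. TsOH in toluene lactonises it to 3-{2-[(2S)-2-(dibenzylamino)propyl]-4,6-dimethoxyphenyl}-7-methoxy-2-benzofuran-1(3H)-one F6. One equivalent of Grignard reagent 12 at −78 °C adds once to the lactone to give the lactol 3-{2-[(2S)-2-(dibenzylamino)propyl]-4,6-dimethoxyphenyl}-1-[2-(1,3-dioxolan-2-yl)ethyl]-7-methoxy-1,3-dihydro-2-benzofuran-1-ol F7. Oxidation of its ring-opened hydroxy ketone form (Dess–Martin periodinane, NaHCO3, CH2Cl2) gives 16, where the route continues with step 7.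

**Further compounds**

F1 | step 8 | (P)-1-{2-[(2S)-2-(dibenzylamino)propyl]-4,6-dimethoxyphenyl}-4-hydroxy-5-methoxynaphthalene-2-carbaldehyde (axis epimer of 20) | O=Cc1cc(O)c2c(OC)cccc2c1-c1c(OC)cc(OC)cc1C[C@H](C)N(Cc1ccccc1)Cc1ccccc1
F2 | step 11 | (M)-[1-{2-[(2S)-2-(dibenzylamino)propyl]-4,6-dimethoxyphenyl}-4,5-dimethoxynaphthalen-2-yl]methyl methanesulfonate | CS(=O)(=O)OCc1cc(OC)c2c(OC)cccc2c1-c1c(OC)cc(OC)cc1C[C@H](C)N(Cc1ccccc1)Cc1ccccc1
F3 | step 11 | (P)-(2S)-N,N-dibenzyl-1-[2-(4,5-dimethoxy-2-methylnaphthalen-1-yl)-3,5-dimethoxyphenyl]propan-2-amine | Cc1cc(OC)c2c(OC)cccc2c1-c1c(OC)cc(OC)cc1C[C@H](C)N(Cc1ccccc1)Cc1ccccc1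
F4 | step 6 | N,N-diethyl-2-lithio-6-methoxybenzamide | CCN(CC)C(=O)c1c(OC)cccc1[Li]
F5 | step 6 | N,N-diethyl-2-({2-[(2S)-2-(dibenzylamino)propyl]-4,6-dimethoxyphenyl}(hydroxy)methyl)-6-methoxybenzamide | CCN(CC)C(=O)c1c(OC)cccc1C(O)c1c(OC)cc(OC)cc1C[C@H](C)N(Cc1ccccc1)Cc1ccccc1
F6 | step 6 | 3-{2-[(2S)-2-(dibenzylamino)propyl]-4,6-dimethoxyphenyl}-7-methoxy-2-benzofuran-1(3H)-one | O=C1OC(c2c(OC)cc(OC)cc2C[C@H](C)N(Cc2ccccc2)Cc2ccccc2)c2cccc(OC)c12
F7 | step 6 | 3-{2-[(2S)-2-(dibenzylamino)propyl]-4,6-dimethoxyphenyl}-1-[2-(1,3-dioxolan-2-yl)ethyl]-7-methoxy-1,3-dihydro-2-benzofuran-1-ol | OC1(CCC2OCCO2)OC(c2c(OC)cc(OC)cc2C[C@H](C)N(Cc2ccccc2)Cc2ccccc2)c2cccc(OC)c12
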